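The data are calculated from invented constants, and the scatter is random.

I read the target column first.

| flask | starting material | remark | time |
|---|---|---|---|
| winter | 6 mM | run made earlier |  |
| noon | 9 mM | run made earlier |  |
| flask | 12 mM |  | 20 h |

| run | time / h | target / % | crystals / % |
|---|---|---|---|
| winter | 0.833 | 1 | 0 |
| winter | 2.50 | 11 | 2 |
| winter | 4.00 | 17 | 4 |
| winter | 6.00 | 17 | 6 |
| winter | 10.0 | 30 | 14 |
| winter | 12.0 | 36 | 23 |
| noon | 2.00 | 5 | 1 |
| noon | 4.00 | 14 | 4 |
| noon | 6.00 | 24 | 10 |
| noon | 8.00 | 27 | 14 |
| noon | 10.0 | 33 | 20 |
| noon | 12.0 | 39 | 25 |

(scatter of a reading: 2 percentage points)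

- amounts and yields of target count crystals too
- given per volume of solution although it is solid: crystals
- the numbers in the tables scatter with a standard deviation of 2 percentage points

- the target and crystals together standing at 20 h, as a percentage of the starting material charged
- concentration of target in solution at 20 h, in percent of saturation

1. The target column already counts crystals, so I take it as it stands for the asked total. The noon run reads 39% at 12.0 h, and the winter run reads 36% at 12.0 h.

2. My first way uses those last readings. Noon gives 16.8 h and winter gives 18.6 h. These come from different charges and lie close, so I carry their mean, 17.7 h. This is the rise half-time: the time in which the part of the charge not yet target falls to half, an apparent first-order half-life. For the flask at 12 mM it gives 54.2% at 20 h.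

3. My second way is a straight line through the noon run, which gives 66.2%. The two ways part by 12 points. But at 29.9 h the line reaches the whole charge, and past that it counts more target than was charged. The line cheats, so I keep 54.2%.

4. In the noon run at 12.0 h, c(target), the dissolved target, reads 1.26 mM. Crystals in the noon run read 1% at 2.00 h and 25% at 12.0 h, a rise well beyond the scatter, so I take the noon solution to stand above saturation. I can put no firm figure on how far.

5. The forecast says 82% (75% to 90%) and 1200% of saturation (500% to 4000%). Its ground: “Adding target and crystals gives totals”. My 54.2% lies below its low end.

6. The flask stands at 54.5% at 20 h, with c(target) at 407% of saturation.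

    target ⇌ isomer of the product (K = 2.90, k = 0.00706 min⁻¹)
    crystals ⇌ target, rate k2*(cs2 - [target]) while solid is left; crystals form when [target] > cs2 (solubility = 0.270 mM, k = 0.00477 min⁻¹)
    starting material ⇌ target (K = 1.80, k = 5.56 × 10⁻⁴ min⁻¹)
    isomer of the product ⇌ starting material (k = 7.46 × 10⁻⁴ min⁻¹)

Beside the target it holds 37.3% as isomer of the product and 8.20% as starting material. The rise half-time of 17.7 h gave 54.2% for this flask. Carried to the same flask read at 2.0 d, it gives 84.7%, and that flask stands at 81.4%.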